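**Plan**

- Retrosynthetic cuts, in order: the 2-methylbutanoate C–O bond; then, after a carboxyl group is formally added to the OCH2 carbon, the bond from that carbon to the ring CH lying between C(CH3)2 and C(CH3)=CH (retro-Ireland–Claisen); then the aryloxyacetate ester C–O bond; then the ring C–O bond next to the gem-dimethyl carbon, back to an achiral dienone.
- Enabling feature: the trisubstituted ring double bond C(CH3)=CH lies β,γ to the exocyclic CH2, so ring CH–C(CH3)=CH is the transposed allyl unit of a 2-methylcyclohex-2-en-1-yl ester. The umbelliferone oxygen makes the migrating carbon an enolisable glycolate position, and a carboxyl group is the traceless activator.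
- Forward order: the carbocycle is bought; the oxygen at the future acyloxy carbon goes in first, then a temporary allylic carbinol; the coumarin half is tied on as an ester and joined C–C by a [3,3] shift; CO2 removal, desilylation and acylation finish the route.
- Stereochemistry: the acyloxy carbon (R) comes from catalyst-controlled conjugate borylation; the temporary carbinol (cis) from substrate-controlled 1,2-reduction; the ring CH (S) from suprafacial 1,3-transfer of the carbinol configuration; the side-chain centre from (R)-2-methylbutanoic acid.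

Key step: step 6

Remark: 2,4,4-trimethylcyclohex-2-en-1-one, [(2-oxo-2H-chromen-7-yl)oxy]acetic acid and (R)-2-methylbutanoic acid are taken as catalogue compounds.

**Step 1**
Reactants: 1 2,4,4-trimethylcyclohex-2-en-1-one
Product: 2 2,4,4-trimethylcyclohexa-2,5-dien-1-one
Conditions: DDQ, 1,4-dioxane, 100 °C
Reagents that add atoms: none
Why: DDQ dehydrogenation of a 4,4-disubstituted cyclohexenone should proceed by enolisation toward the CH2 next to the carbonyl and hydride abstraction from the CH2 next to the quaternary carbon, which also blocks aromatisation, so the cross-conjugated dienone is the end point; no stereocentre is involved.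

**Step 2**
Reactants: 2 2,4,4-trimethylcyclohexa-2,5-dien-1-one
Product: 4 (5R)-5-hydroxy-2,4,4-trimethylcyclohex-2-en-1-one, via pinacol boronate 3 (not isolated)
Conditions: B2pin2, CuCl (cat.), NaOt-Bu (cat.), Josiphos-type ferrocenyl bisphosphine (cat., antipode selected in a first small run for the 5R series), MeOH, THF, rt; then NaBO3·4H2O, THF/H2O, rt
Reagents that add atoms: sodium perborate, [Na+].[Na+].O[B-]1(O)OO[B-](O)(O)OO1
Why: Copper(I)-catalysed asymmetric conjugate borylation of a cyclic enone: the ligated Cu–Bpin species should add to the α-unsubstituted enone unit in preference to the α-methylated one, the chiral bisphosphine selects the face of the β-carbon so that the C–B centre is R, and perborate oxidation replaces boron by oxygen with retention.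

**Step 3**
Reactants: 4 (5R)-5-hydroxy-2,4,4-trimethylcyclohex-2-en-1-one
Product: 5 (5R)-5-(tert-butyldimethylsilyloxy)-2,4,4-trimethylcyclohex-2-en-1-one
Conditions: TBSOTf, 2,6-lutidine, CH2Cl2, −78 °C → 0 °C
Reagents that add atoms: tert-butyldimethylsilyl trifluoromethanesulfonate, CC(C)(C)[Si](C)(C)OS(=O)(=O)C(F)(F)F
Why: Silylation of a hindered secondary alcohol with the silyl triflate and a hindered pyridine base, run cold so that the β-hydroxy ketone does not eliminate back to 2; the stereocentre is untouched.

**Step 4**
Reactants: 5 (5R)-5-(tert-butyldimethylsilyloxy)-2,4,4-trimethylcyclohex-2-en-1-one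
Product: 6 (1S,5R)-5-(tert-butyldimethylsilyloxy)-2,4,4-trimethylcyclohex-2-en-1-ol
Conditions: NaBH4, CeCl3·7H2O, MeOH, −78 °C
Reagents that add atoms: none
Why: Luche 1,2-reduction: cerium-assisted borohydride should attack the carbonyl from the ring face opposite the 5-silyloxy group (axial attack on the half-chair, the usual course for 5-substituted cyclohex-2-enones), which sets the new carbinol centre as 1S, cis to the silyloxy group, without conjugate reduction.

**Step 5**
Reactants: 6 (1S,5R)-5-(tert-butyldimethylsilyloxy)-2,4,4-trimethylcyclohex-2-en-1-ol; 7 [(2-oxo-2H-chromen-7-yl)oxy]acetic acid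
Product: 8 (1S,5R)-5-(tert-butyldimethylsilyloxy)-2,4,4-trimethylcyclohex-2-en-1-yl 2-[(2-oxo-2H-chromen-7-yl)oxy]acetate
Conditions: DCC, DMAP (cat.), CH2Cl2/DMF, 0 °C → rt
Reagents that add atoms: none
Why: Steglich esterification (carbodiimide activation, DMAP acyl transfer) acylates the allylic alcohol at oxygen, so the carbinol configuration is retained and no new stereocentre arises.

**Step 6**
Reactants: 8 (1S,5R)-5-(tert-butyldimethylsilyloxy)-2,4,4-trimethylcyclohex-2-en-1-yl 2-[(2-oxo-2H-chromen-7-yl)oxy]acetate
Product: 11 2-[(1S,5R)-5-(tert-butyldimethylsilyloxy)-2,6,6-trimethylcyclohex-2-en-1-yl]-2-[(2-oxo-2H-chromen-7-yl)oxy]acetic acid (both epimers at the acid α-carbon), via silyl ketene acetal 9 (not isolated), via trimethylsilyl ester 10 (not isolated)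
Conditions: TMSCl/Et3N (premixed), LiHMDS, THF, −78 °C; then rt → 60 °C; aq. citric acid work-up
Reagents that add atoms: none
Why: LiHMDS removes a proton from the OCH2 carbon of 8 (acidified by the aryloxy group and the least hindered acidic C–H) and TMSCl traps the chelated enolate as ketene acetal 9, which on warming undergoes a concerted [3,3]-sigmatropic shift in which the allylic C–O bond breaks, the aryloxy-bearing carbon bonds to the alkene CH next to the C(CH3)2 group, and the double bond moves to its position in the target. The closest known reaction type is the Ireland–Claisen rearrangement of glycolate (α-alkoxyacetate) esters of cyclohex-2-en-1-ols. No ring is closed in the product; the six-membered array exists only in the chair- or boat-like transition state. The new ring stereocentre (1S in 11) is controlled by the suprafacial course of the shift: the carbon arrives on the face from which the oxygen leaves, and because that oxygen was set cis to the silyloxy group in step 4 the new substituent ends up cis to it as the target requires, while the exocyclic α-centre forms without control and is erased in step 7. The step needs chemoselective enolisation in the presence of the coumarin lactone, which a hindered non-nucleophilic amide base at −78 °C with internal silyl trapping should secure, and it needs C–C bond formation beside a quaternary carbon, for which an intramolecular pericyclic shift driven by C=O formation is well suited. Regiochemistry is not in question because 9 contains a single allyl vinyl ether unit.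

**Step 7**
Reactants: 11 2-[(1S,5R)-5-(tert-butyldimethylsilyloxy)-2,6,6-trimethylcyclohex-2-en-1-yl]-2-[(2-oxo-2H-chromen-7-yl)oxy]acetic acid
Product: 13 7-{[(1S,5R)-5-(tert-butyldimethylsilyloxy)-2,6,6-trimethylcyclohex-2-en-1-yl]methoxy}-2H-chromen-2-one, via Barton ester 12 (not isolated)
Conditions: N-hydroxypyridine-2-thione, DCC, DMAP (cat.), CH2Cl2, 0 °C → rt, dark; then t-BuSH, visible light (tungsten lamp), rt
Reagents that add atoms: none
Why: Barton reductive decarboxylation: thiohydroxamate ester 12 undergoes light-induced radical chain fragmentation with loss of CO2 to an oxygen-stabilised α-aryloxyalkyl radical that abstracts hydrogen from the thiol, turning the uncontrolled α-centre into the CH2 group while the adjacent ring stereocentre, never a radical site, is preserved.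

**Step 8**
Reactants: 13 7-{[(1S,5R)-5-(tert-butyldimethylsilyloxy)-2,6,6-trimethylcyclohex-2-en-1-yl]methoxy}-2H-chromen-2-one
Product: 14 7-{[(1S,5R)-5-hydroxy-2,6,6-trimethylcyclohex-2-en-1-yl]methoxy}-2H-chromen-2-one
Conditions: HF·pyridine, pyridine, THF, 0 °C → rt
Reagents that add atoms: none
Why: Fluoride-mediated Si–O cleavage under non-basic conditions removes the silyl ether without opening the coumarin lactone or touching either stereocentre.

**Step 9**
Reactants: 14 7-{[(1S,5R)-5-hydroxy-2,6,6-trimethylcyclohex-2-en-1-yl]methoxy}-2H-chromen-2-one; 15 (R)-2-methylbutanoic acid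
Product: 17 (1R,5S)-4,6,6-trimethyl-5-{[(2-oxo-2H-chromen-7-yl)oxy]methyl}cyclohex-3-en-1-yl (2R)-2-methylbutanoate, via mixed anhydride 16 (not isolated)
Conditions: 15, 2,4,6-trichlorobenzoyl chloride, Et3N, THF, rt; then 14, DMAP, toluene, rt
Reagents that add atoms: none
Why: Yamaguchi esterification: mixed anhydride 16 with DMAP acylates the hindered secondary alcohol at oxygen with retention at the carbinol carbon, and the (R) centre of the acyl group is brought in with acid 15, the mild conditions guarding it against epimerisation.

**Compound list**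

1 | 2,4,4-trimethylcyclohex-2-en-1-one | CC1=CC(C)(C)CCC1=O | starting material
2 | 2,4,4-trimethylcyclohexa-2,5-dien-1-one | CC1=CC(C)(C)C=CC1=O | intermediate
3 | (5R)-2,4,4-trimethyl-5-(4,4,5,5-tetramethyl-1,3,2-dioxaborolan-2-yl)cyclohex-2-en-1-one | CC1(C)OB(OC1(C)C)[C@@H]2CC(=O)C(C)=CC2(C)C | intermediate
4 | (5R)-5-hydroxy-2,4,4-trimethylcyclohex-2-en-1-one | O[C@@H]1CC(=O)C(C)=CC1(C)C | intermediate
5 | (5R)-5-(tert-butyldimethylsilyloxy)-2,4,4-trimethylcyclohex-2-en-1-one | CC(C)(C)[Si](C)(C)O[C@@H]1CC(=O)C(C)=CC1(C)C | intermediate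
6 | (1S,5R)-5-(tert-butyldimethylsilyloxy)-2,4,4-trimethylcyclohex-2-en-1-ol | CC(C)(C)[Si](C)(C)O[C@@H]1C[C@H](O)C(C)=CC1(C)C | intermediate
7 | [(2-oxo-2H-chromen-7-yl)oxy]acetic acid | OC(=O)COc1ccc2ccc(=O)oc2c1 | starting material
8 | (1S,5R)-5-(tert-butyldimethylsilyloxy)-2,4,4-trimethylcyclohex-2-en-1-yl 2-[(2-oxo-2H-chromen-7-yl)oxy]acetate | CC(C)(C)[Si](C)(C)O[C@@H]1C[C@H](OC(=O)COc2ccc3ccc(=O)oc3c2)C(C)=CC1(C)C | intermediate
9 | (Z)-ketene trimethylsilyl acetal of 8 (the geometry has no bearing on the route) | CC(C)(C)[Si](C)(C)O[C@@H]1C[C@H](O/C(O[Si](C)(C)C)=C/Oc2ccc3ccc(=O)oc3c2)C(C)=CC1(C)C | intermediate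
10 | trimethylsilyl 2-[(1S,5R)-5-(tert-butyldimethylsilyloxy)-2,6,6-trimethylcyclohex-2-en-1-yl]-2-[(2-oxo-2H-chromen-7-yl)oxy]acetate (both α-epimers) | CC(C)(C)[Si](C)(C)O[C@@H]1CC=C(C)[C@H](C(Oc2ccc3ccc(=O)oc3c2)C(=O)O[Si](C)(C)C)C1(C)C | intermediate
11 | 2-[(1S,5R)-5-(tert-butyldimethylsilyloxy)-2,6,6-trimethylcyclohex-2-en-1-yl]-2-[(2-oxo-2H-chromen-7-yl)oxy]acetic acid (both α-epimers) | CC(C)(C)[Si](C)(C)O[C@@H]1CC=C(C)[C@H](C(Oc2ccc3ccc(=O)oc3c2)C(=O)O)C1(C)C | intermediate
12 | 2-thioxopyridin-1(2H)-yl ester of 11 | CC(C)(C)[Si](C)(C)O[C@@H]1CC=C(C)[C@H](C(Oc2ccc3ccc(=O)oc3c2)C(=O)On2ccccc2=S)C1(C)C | intermediate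
13 | 7-{[(1S,5R)-5-(tert-butyldimethylsilyloxy)-2,6,6-trimethylcyclohex-2-en-1-yl]methoxy}-2H-chromen-2-one | CC(C)(C)[Si](C)(C)O[C@@H]1CC=C(C)[C@H](COc2ccc3ccc(=O)oc3c2)C1(C)C | intermediate
14 | 7-{[(1S,5R)-5-hydroxy-2,6,6-trimethylcyclohex-2-en-1-yl]methoxy}-2H-chromen-2-one | O[C@@H]1CC=C(C)[C@H](COc2ccc3ccc(=O)oc3c2)C1(C)C | intermediate
15 | (R)-2-methylbutanoic acid | CC[C@@H](C)C(=O)O | starting material
16 | (2R)-2-methylbutanoic 2,4,6-trichlorobenzoic anhydride | CC[C@@H](C)C(=O)OC(=O)c1c(Cl)cc(Cl)cc1Cl | intermediate
17 | (1R,5S)-4,6,6-trimethyl-5-{[(2-oxo-2H-chromen-7-yl)oxy]methyl}cyclohex-3-en-1-yl (2R)-2-methylbutanoate | CC[C@@H](C)C(=O)O[C@@H]1CC=C(C)[C@H](COc2ccc3ccc(=O)oc3c2)C1(C)C | target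

**Step count**

Total steps: 9. Longest linear sequence: 9 steps (1 → 17); 7 and 15 are purchased and enter at steps 5 and 9.

**Steps most likely to fail**

Step 6. The amide base or the ester enolate may attack the coumarin lactone before silylation. The [3,3] shift may also be slow, because in the reactive half-chair the axial silyloxy group lies on the ring face that the migrating carbon must cross, which leaves the ketene acetal time to decompose. The fallback sets out from 6 and returns at 13, so it also bypasses step 7. Alcohol 6 would be O-alkylated with (iodomethyl)tributylstannane (KH, THF, 0 °C → rt) to tributyl({[(1S,5R)-5-(tert-butyldimethylsilyloxy)-2,4,4-trimethylcyclohex-2-en-1-yl]oxy}methyl)stannane F1. Tin–lithium exchange with n-BuLi in THF at −78 °C should trigger the [2,3]-Wittig–Still rearrangement, with the same suprafacial transfer, to [(1S,5R)-5-(tert-butyldimethylsilyloxy)-2,6,6-trimethylcyclohex-2-en-1-yl]methanol F2. Mitsunobu etherification of F2 with umbelliferone (PPh3, DIAD, toluene, rt → 60 °C) would then give 13.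

Step 2. Face discrimination at the β-carbon may be poor, the copper–boryl addition may be slow at a carbon flanked by a quaternary centre, or the methylated enone unit may be borylated as well. The fallback sets out from 2 and returns at 4. Amine-salt-catalysed asymmetric nucleophilic epoxidation of the unsubstituted enone unit (9-amino-9-deoxy-epi-quinine trifluoroacetate salt or its pseudoenantiomer, aq. H2O2, dioxane, 30–50 °C) would give (1S,6S)-3,5,5-trimethyl-7-oxabicyclo[4.1.0]hept-3-en-2-one F3. Reductive cleavage of the Cα–O bond of this epoxy ketone (PhSeSePh, NaBH4, AcOH, EtOH, 0 °C) would then give 4.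

Step 4. Hydride delivery may show poor facial selectivity, giving the trans carbinol, which would transfer the wrong configuration in step 6. The fallback sets out from 5 and returns at 8. The trans epimer from the reduction, (1R,5R)-5-(tert-butyldimethylsilyloxy)-2,4,4-trimethylcyclohex-2-en-1-ol F4, would be coupled with acid 7 under Mitsunobu conditions (PPh3, DIAD, THF, 0 °C → rt). This esterifies with inversion at the carbinol carbon and delivers 8 directly, replacing step 5 for that epimer.

**Further compounds**

F1 | step 6 | tributyl({[(1S,5R)-5-(tert-butyldimethylsilyloxy)-2,4,4-trimethylcyclohex-2-en-1-yl]oxy}methyl)stannane | CC(C)(C)[Si](C)(C)O[C@@H]1C[C@H](OC[Sn](CCCC)(CCCC)CCCC)C(C)=CC1(C)C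
F2 | step 6 | [(1S,5R)-5-(tert-butyldimethylsilyloxy)-2,6,6-trimethylcyclohex-2-en-1-yl]methanol | CC(C)(C)[Si](C)(C)O[C@@H]1CC=C(C)[C@H](CO)C1(C)C
F3 | step 2 | (1S,6S)-3,5,5-trimethyl-7-oxabicyclo[4.1.0]hept-3-en-2-one | O1[C@@H]2[C@H]1C(=O)C(C)=CC2(C)C
F4 | step 4 | (1R,5R)-5-(tert-butyldimethylsilyloxy)-2,4,4-trimethylcyclohex-2-en-1-ol | CC(C)(C)[Si](C)(C)O[C@@H]1C[C@@H](O)C(C)=CC1(C)C
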